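**Retrosynthetic overview**

1. The strategy rests on ring B: C6 (carbinol carbon, attached to the C5=C10 double bond shared with ring A) and its neighbour C7 (acetoxy carbon) form an acyloin-level pair. As the 7β-hydroxy-6-ketone 17 this pair is the retron of an α-ketol ring expansion of the ring-B-contracted cyclopentene 16, in which C6 carries OH and CHO and C7 is the formyl carbon (bond made: C7–C8).
2. 16 ⇐ hydrindenone 13 (C6=O → C6=CH2 → diol → aldehyde). 13 ⇐ Nazarov cyclisation (bond C9–C10) of dienynone 10. 10 ⇐ Shapiro vinyllithium 9 (ring A, from 2,2-dimethylcyclohexanone) + Weinreb amide 6 (enol triflate of ethyl 2-methylacetoacetate + alkyne 4).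
3. Control element for C8: two saturated groups of like size on C9 would leave the epimerisable C8 methyl without a preferred side. C11–C12 is therefore carried as an alkyne through the cyclisation, so that C8 settles cis to the slim alkyne (trans to the C9 methyl); the alkyne is hydrogenated afterwards.
4. After the ring expansion: C6 reduction to the cis-6β,7β-diol level, side chain (C13 carbinol, C14=C15) by HWE, Sharpless epoxidation and reductive epoxide opening, and C7-selective acetylation last.
5. Order of ring formation: ring A (purchased) → cyclopentenone ring C5–C6–C8–C9–C10 (step 7) → ring B by one-carbon expansion of that ring (step 12).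

Key step: step 12

Remark: halimane locants are used for all intermediates (in the hydrindene compounds indene C1 = C6, C2 = C8, C3 = C9, C3a = C10, C7 = C4, C7a = C5, and C7 is the exocyclic one-carbon unit on C6); β is the face of the C9 methyl (C20), α that of the C9 side chain, and every compound from 12 on has 8α-CH3 (C17), 9β-CH3 and the 9α side chain.

**Route**

Step 1
Reactants: 1 ethyl 2-methylacetoacetate
Product: 2 ethyl (Z)-2-methyl-3-(trifluoromethylsulfonyloxy)but-2-enoate (triflate cis to the ester)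
Conditions: NaH, Et2O, 0 °C; then Tf2O, 0 °C
Reagents that add atoms: trifluoromethanesulfonic anhydride, O=S(=O)(OS(=O)(=O)C(F)(F)F)C(F)(F)F
Why: O-triflation of the sodium-chelated enolate of the β-keto ester (enol triflate formation) should give the isomer with the triflate cis to the ester, which fixes the geometry of the later tetrasubstituted alkene.

Step 2
Reactants: 3 but-3-yn-2-one
Product: 4 2-ethynyl-2-methyl-1,3-dioxolane
Conditions: TMSOCH2CH2OTMS, TMSOTf (cat.), CH2Cl2, −78 °C
Reagents that add atoms: 1,2-bis(trimethylsilyloxy)ethane, C[Si](C)(C)OCCO[Si](C)(C)C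
Why: Lewis-acid-catalysed ketalisation with the bis-silyl ether of ethylene glycol runs at low temperature under aprotic conditions, which avoids conjugate addition of the glycol to the ynone.

Step 3
Reactants: 2 ethyl (Z)-2-methyl-3-(trifluoromethylsulfonyloxy)but-2-enoate; 4 2-ethynyl-2-methyl-1,3-dioxolane
Product: 5 ethyl (Z)-2,3-dimethyl-5-(2-methyl-1,3-dioxolan-2-yl)pent-2-en-4-ynoate (alkynyl cis to the ester)
Conditions: PdCl2(PPh3)2 (cat.), CuI (cat.), Et3N, DMF, rt
Reagents that add atoms: none
Why: Sonogashira coupling of the electron-poor alkenyl triflate proceeds with retention of geometry, so the alkynyl arm (C11≡C12) ends up cis to the ester and will be the small inside substituent at C9 in the cyclisation.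

Step 4
Reactants: 5 ethyl (Z)-2,3-dimethyl-5-(2-methyl-1,3-dioxolan-2-yl)pent-2-en-4-ynoate
Product: 6 (Z)-N-methoxy-N,2,3-trimethyl-5-(2-methyl-1,3-dioxolan-2-yl)pent-2-en-4-ynamide
Conditions: MeNH(OMe)·HCl, i-PrMgCl, THF, −20 → 0 °C
Reagents that add atoms: N,O-dimethylhydroxylamine hydrochloride, CNOC.Cl
Why: Aminolysis of the ester by the chloromagnesium amide (Weinreb amide formation) acts at the ester carbonyl only and leaves alkene geometry and ketal untouched.

Step 5
Reactants: 7 2,2-dimethylcyclohexanone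
Product: 8 (E)-N'-(2,2-dimethylcyclohexylidene)-2,4,6-triisopropylbenzenesulfonohydrazide
Conditions: 2,4,6-triisopropylbenzenesulfonohydrazide, HCl (cat.), MeCN, rt
Reagents that add atoms: 2,4,6-triisopropylbenzenesulfonohydrazide, CC(C)c1cc(C(C)C)c(S(=O)(=O)NN)c(C(C)C)c1
Why: Acid-catalysed hydrazone formation places the sulfonamide nitrogen anti to the quaternary carbon, the geometry needed for syn-directed deprotonation of the only α-CH2 in the next step.

Step 6
Reactants: 8 (E)-N'-(2,2-dimethylcyclohexylidene)-2,4,6-triisopropylbenzenesulfonohydrazide; 6 (Z)-N-methoxy-N,2,3-trimethyl-5-(2-methyl-1,3-dioxolan-2-yl)pent-2-en-4-ynamide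
Product: 10 (Z)-1-(6,6-dimethylcyclohex-1-en-1-yl)-2,3-dimethyl-5-(2-methyl-1,3-dioxolan-2-yl)pent-2-en-4-yn-1-one, via 6,6-dimethylcyclohex-1-enyllithium 9 (not isolated)
Conditions: n-BuLi (2.1 equiv), THF–TMEDA, −78 → 0 °C; then 6, −78 → 0 °C; aq. NH4Cl
Reagents that add atoms: none
Why: In the Shapiro reaction the hydrazone dianion loses sulfinate and N2 to give the vinyllithium at the former carbonyl carbon (C5), which adds only once to the Weinreb amide because the chelated tetrahedral intermediate survives until work-up.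

Step 7
Reactants: 10 (Z)-1-(6,6-dimethylcyclohex-1-en-1-yl)-2,3-dimethyl-5-(2-methyl-1,3-dioxolan-2-yl)pent-2-en-4-yn-1-one
Product: 12 (2S,3S)-2,3,7,7-tetramethyl-3-[(2-methyl-1,3-dioxolan-2-yl)ethynyl]-2,3,4,5,6,7-hexahydro-1H-inden-1-one (8α-CH3; 9β-CH3; 9α-alkynyl), via C8-epimeric hydrindenone 11 (not isolated)
Conditions: chiral confined Brønsted acid (imidodiphosphorimidate type, 5 mol%), toluene, −20 °C → rt; then DBU (0.2 equiv), rt
Reagents that add atoms: none
Why: In this Nazarov cyclisation the hydroxypentadienyl cation closes by 4π conrotation to form C9–C10 (H and the slim alkyne as inside groups), the chiral counter-anion (antipode chosen for the configuration drawn) decides the sense of conrotation and hence C9, loss of H10 and tautomerisation give the C5=C10 enone, and base equilibration of the enolisable C8 should favour the methyl cis to the rod-like alkyne and trans to the C9 methyl, the minor epimer being recycled through the same equilibration.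

Step 8
Reactants: 12 (2S,3S)-2,3,7,7-tetramethyl-3-[(2-methyl-1,3-dioxolan-2-yl)ethynyl]-2,3,4,5,6,7-hexahydro-1H-inden-1-one
Product: 13 (2S,3R)-2,3,7,7-tetramethyl-3-[2-(2-methyl-1,3-dioxolan-2-yl)ethyl]-2,3,4,5,6,7-hexahydro-1H-inden-1-one
Conditions: H2 (1 atm), 10% Pd/C, EtOAc, rt
Reagents that add atoms: none
Why: Catalytic hydrogenation saturates the unhindered alkyne to C11H2–C12H2 while the tetrasubstituted, doubly flanked enone double bond should resist, and the neutral conditions do not enolise C8, whose configuration is from here on only kinetically held.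

Step 9
Reactants: 13 (2S,3R)-2,3,7,7-tetramethyl-3-[2-(2-methyl-1,3-dioxolan-2-yl)ethyl]-2,3,4,5,6,7-hexahydro-1H-inden-1-one
Product: 14 2,3,7,7-tetramethyl-1-methylidene-3-[2-(2-methyl-1,3-dioxolan-2-yl)ethyl]-2,3,4,5,6,7-hexahydro-1H-indene (C6=C7H2 exocyclic; 8α-CH3; 9β-CH3)
Conditions: Cp2TiMe2, toluene–THF, 65 °C, dark
Reagents that add atoms: dimethyltitanocene, C[Ti](C)(C1C=CC=C1)C1C=CC=C1
Why: Petasis methylenation is thermal and non-basic, so the hindered, enolisable C6 ketone is turned into the exocyclic methylene (C7) without epimerising C8.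

Step 10
Reactants: 14 2,3,7,7-tetramethyl-1-methylidene-3-[2-(2-methyl-1,3-dioxolan-2-yl)ethyl]-2,3,4,5,6,7-hexahydro-1H-indene
Product: 15 1-(hydroxymethyl)-2,3,7,7-tetramethyl-3-[2-(2-methyl-1,3-dioxolan-2-yl)ethyl]-2,3,4,5,6,7-hexahydro-1H-inden-1-ol (6β-OH; 6α-CH2OH)
Conditions: OsO4 (2 mol%), NMO, acetone–H2O, 0 °C
Reagents that add atoms: osmium tetroxide, O=[Os](=O)(=O)=O; N-methylmorpholine N-oxide, C[N+]1([O-])CCOCC1; water, O
Why: Catalytic osmium tetroxide dihydroxylation (Upjohn conditions) takes the terminal 1,1-disubstituted alkene of the diene rather than the tetrasubstituted C5=C10 bond and should approach from the β face, anti to the adjacent C8 methyl and the C9 side chain, which places the tertiary OH β and the CH2OH (C7) α.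

Step 11
Reactants: 15 1-(hydroxymethyl)-2,3,7,7-tetramethyl-3-[2-(2-methyl-1,3-dioxolan-2-yl)ethyl]-2,3,4,5,6,7-hexahydro-1H-inden-1-ol
Product: 16 1-hydroxy-2,3,7,7-tetramethyl-3-[2-(2-methyl-1,3-dioxolan-2-yl)ethyl]-2,3,4,5,6,7-hexahydro-1H-indene-1-carbaldehyde (6β-OH; 6α-CHO)
Conditions: SO3·pyridine, DMSO, i-Pr2NEt, CH2Cl2, 0 °C
Reagents that add atoms: none
Why: Parikh–Doering oxidation converts only the primary alcohol, the tertiary allylic alcohol being inert, and its mild non-acidic conditions deliver the rearrangement-prone α-hydroxy aldehyde, which is used without chromatography.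

Step 12
Reactants: 16 1-hydroxy-2,3,7,7-tetramethyl-3-[2-(2-methyl-1,3-dioxolan-2-yl)ethyl]-2,3,4,5,6,7-hexahydro-1H-indene-1-carbaldehyde
Product: 17 13,13-(ethylenedioxy)-7β-hydroxy-14,15-dinorhalim-5(10)-en-6-one
Conditions: Al(Ot-Bu)3 (0.3 equiv), toluene, 60 °C (crude 16)
Reagents that add atoms: none
Why: Aluminium binds the C6 alkoxide and the formyl oxygen in a syn-periplanar five-membered chelate, so that the C6–C8 and C6–C5 bonds stand perpendicular to the chelate plane and either can shift suprafacially to the formyl carbon while C6 becomes a carbonyl, an α-ketol (acyloin) rearrangement of the kind known for 1-formyl- and 1-acylcyclopentanols and for the D-homoannulation of 17-hydroxy-20-oxo steroids. Ring B is closed not by cyclisation but by one-carbon ring expansion: C8 migrates with retention from C6 to C7 (new bond C7–C8) and the cyclopentene becomes the cyclohexenone. The only new stereocentre, C7, is set by the chelate: with O6 on the β face and the formyl group on the α face, the syn-periplanar formyl oxygen ends up β after the C8 shift, trans to the C8 methyl, which is also the equatorial arrangement to which the epimerisable ketol carbon would relax. The step needs the C8 shift and not the C5 (alkenyl) shift; this is secured thermodynamically, because the aldehyde-to-ketone change and the loss of cyclopentene strain make the expansion downhill, only the product of C8 shift has its ketone conjugated with C5=C10, and the non-conjugated isomer from C5 shift can drain into 17 through the shared aluminium enediolate under the same conditions. C8 is not α to the C6 carbonyl of 17, so its configuration should survive, and the side-chain dioxolane is inert to the aluminium alkoxide.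

Step 13
Reactants: 17 13,13-(ethylenedioxy)-7β-hydroxy-14,15-dinorhalim-5(10)-en-6-one
Product: 18 7β-(tert-butyldimethylsilyloxy)-13,13-(ethylenedioxy)-14,15-dinorhalim-5(10)-en-6-one
Conditions: TBSOTf (1.1 equiv), 2,6-lutidine, CH2Cl2, −78 °C
Reagents that add atoms: tert-butyldimethylsilyl trifluoromethanesulfonate, CC(C)(C)[Si](C)(C)OS(=O)(=O)C(F)(F)F
Why: Silyl triflate with lutidine at low temperature silylates the only hydroxyl faster than it enolises the ketone or opens the ketal (silyl ether formation), which masks C7–OH and makes the C7 substituent bulky for the reduction.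

Step 14
Reactants: 18 7β-(tert-butyldimethylsilyloxy)-13,13-(ethylenedioxy)-14,15-dinorhalim-5(10)-en-6-one
Product: 19 7β-(tert-butyldimethylsilyloxy)-13,13-(ethylenedioxy)-14,15-dinorhalim-5(10)-en-6β-ol
Conditions: L-Selectride, THF, −78 °C
Reagents that add atoms: none
Why: The bulky trialkylborohydride should reduce the C6 ketone in 1,2-fashion (its β-carbon C10 is fully substituted) by equatorial attack from the α face, away from the β-disposed silyloxy group, giving the pseudo-axial 6β alcohol cis to C7–O (L-Selectride reduction of an α-silyloxy ketone).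

Step 15
Reactants: 19 7β-(tert-butyldimethylsilyloxy)-13,13-(ethylenedioxy)-14,15-dinorhalim-5(10)-en-6β-ol
Product: 20 6β,7β-bis(tert-butyldimethylsilyloxy)-13,13-(ethylenedioxy)-14,15-dinorhalim-5(10)-ene
Conditions: TBSOTf, 2,6-lutidine, CH2Cl2, 0 °C → rt
Reagents that add atoms: tert-butyldimethylsilyl trifluoromethanesulfonate, CC(C)(C)[Si](C)(C)OS(=O)(=O)C(F)(F)F
Why: The silyl triflate is reactive enough for the hindered allylic 6β-OH (silyl ether formation), so that both ring oxygens are inert to the base, hydride, titanium and iodination steps of the side-chain sequence.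

Step 16
Reactants: 20 6β,7β-bis(tert-butyldimethylsilyloxy)-13,13-(ethylenedioxy)-14,15-dinorhalim-5(10)-ene
Product: 21 6β,7β-bis(tert-butyldimethylsilyloxy)-14,15-dinorhalim-5(10)-en-13-one
Conditions: PPTS (cat.), acetone–H2O, 50 °C
Reagents that add atoms: water, O
Why: Mild acid-catalysed ketal hydrolysis in wet acetone frees the C13 methyl ketone while secondary TBS ethers tolerate pyridinium tosylate.

Step 17
Reactants: 21 6β,7β-bis(tert-butyldimethylsilyloxy)-14,15-dinorhalim-5(10)-en-13-one; 22 triethyl phosphonoacetate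
Product: 23 ethyl (13E)-6β,7β-bis(tert-butyldimethylsilyloxy)halima-5(10),13-dien-15-oate
Conditions: NaH, THF, 0 → 50 °C
Reagents that add atoms: none
Why: Horner–Wadsworth–Emmons olefination of the unhindered methyl ketone gives mainly the (E)-trisubstituted enoate (ester trans to the chain), and the minor (Z)-isomer is removed by chromatography because alkene geometry decides the later C13 configuration.

Step 18
Reactants: 23 ethyl (13E)-6β,7β-bis(tert-butyldimethylsilyloxy)halima-5(10),13-dien-15-oate
Product: 24 (13E)-6β,7β-bis(tert-butyldimethylsilyloxy)halima-5(10),13-dien-15-ol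
Conditions: DIBAL-H, CH2Cl2, −78 °C; Rochelle salt
Reagents that add atoms: none
Why: DIBAL-H reduces the conjugated ester in 1,2-fashion to the (E)-allylic alcohol at low temperature without touching the silyl ethers or the ring alkene (ester reduction).

Step 19
Reactants: 24 (13E)-6β,7β-bis(tert-butyldimethylsilyloxy)halima-5(10),13-dien-15-ol
Product: 25 (13S,14S)-6β,7β-bis(tert-butyldimethylsilyloxy)-13,14-epoxyhalim-5(10)-en-15-ol
Conditions: Ti(Oi-Pr)4 (10 mol%), L-(+)-diethyl tartrate (12 mol%), t-BuOOH, 4 Å MS, CH2Cl2, −20 °C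
Reagents that add atoms: tert-butyl hydroperoxide, CC(C)(C)OO
Why: Sharpless asymmetric epoxidation is reagent-controlled, so with L-(+)-tartrate the (E)-3,3-disubstituted allylic alcohol should give the (13S,14S)-epoxy alcohol irrespective of the remote ring stereocentres, while the tetrasubstituted ring alkene flanked by a silyl ether is not a substrate.

Step 20
Reactants: 25 (13S,14S)-6β,7β-bis(tert-butyldimethylsilyloxy)-13,14-epoxyhalim-5(10)-en-15-ol
Product: 27 (13S)-6β,7β-bis(tert-butyldimethylsilyloxy)halima-5(10),14-dien-13-ol, via epoxy iodide 26 (not isolated)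
Conditions: I2, PPh3, imidazole, THF, 0 °C; then Zn dust, AcOH–EtOH, rt
Reagents that add atoms: none
Why: Appel-type iodination of the primary alcohol followed by zinc insertion and β-elimination of the epoxide oxygen (reductive epoxide opening) transposes the allylic system without breaking the C13–O bond, so the (13S) tertiary vinyl carbinol arises with retention.

Step 21
Reactants: 27 (13S)-6β,7β-bis(tert-butyldimethylsilyloxy)halima-5(10),14-dien-13-ol
Product: 28 (13S)-halima-5(10),14-diene-6β,7β,13-triol
Conditions: TBAF, THF, 40 °C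
Reagents that add atoms: none
Why: Fluoride cleaves both silyl ethers under non-acidic conditions (desilylation), which spares the ionisable tertiary and secondary allylic alcohols.

Step 22
Reactants: 28 (13S)-halima-5(10),14-diene-6β,7β,13-triol
Product: 29 (6S,7R,8S,9R,13S)-6,13-dihydroxyhalima-5(10),14-dien-7-yl acetate (target CNP0126002.2)
Conditions: Ac2O (1.05 equiv), pyridine, CH2Cl2, 0 °C
Reagents that add atoms: acetic anhydride, CC(=O)OC(C)=O
Why: Selective acetylation with one equivalent of anhydride should take the equatorial C7–OH, because the pseudo-axial allylic C6–OH is shielded by the C4 gem-dimethyl group and the tertiary C13–OH does not react under these conditions, and the equatorial 7-acetate is also the favoured position should acyl migration occur.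

**Compound list**

1 | ethyl 2-methylacetoacetate | CCOC(=O)C(C)C(C)=O | starting material
2 | ethyl (Z)-2-methyl-3-(trifluoromethylsulfonyloxy)but-2-enoate | CCOC(=O)/C(C)=C(C)\OS(=O)(=O)C(F)(F)F | intermediate
3 | but-3-yn-2-one | CC(=O)C#C | starting material
4 | 2-ethynyl-2-methyl-1,3-dioxolane | CC1(C#C)OCCO1 | intermediate
5 | ethyl (Z)-2,3-dimethyl-5-(2-methyl-1,3-dioxolan-2-yl)pent-2-en-4-ynoate | CCOC(=O)/C(C)=C(C)\C#CC1(C)OCCO1 | intermediate
6 | (Z)-N-methoxy-N,2,3-trimethyl-5-(2-methyl-1,3-dioxolan-2-yl)pent-2-en-4-ynamide | CON(C)C(=O)/C(C)=C(C)\C#CC1(C)OCCO1 | intermediate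
7 | 2,2-dimethylcyclohexanone | CC1(C)CCCCC1=O | starting material
8 | (E)-N'-(2,2-dimethylcyclohexylidene)-2,4,6-triisopropylbenzenesulfonohydrazide | CC(C)c1cc(C(C)C)c(S(=O)(=O)N/N=C2\CCCCC2(C)C)c(C(C)C)c1 | intermediate
9 | 6,6-dimethylcyclohex-1-enyllithium | [Li]C1=CCCCC1(C)C | intermediate (not isolated)
10 | (Z)-1-(6,6-dimethylcyclohex-1-en-1-yl)-2,3-dimethyl-5-(2-methyl-1,3-dioxolan-2-yl)pent-2-en-4-yn-1-one | CC1(C)CCCC=C1C(=O)/C(C)=C(C)\C#CC2(C)OCCO2 | intermediate
11 | (3S)-2,3,7,7-tetramethyl-3-[(2-methyl-1,3-dioxolan-2-yl)ethynyl]-2,3,4,5,6,7-hexahydro-1H-inden-1-one, mixture of C8 (indene C2) epimers | CC1(C#C[C@@]2(C)C3=C(C(C)(C)CCC3)C(=O)C2C)OCCO1 | intermediate (not isolated)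
12 | (2S,3S)-2,3,7,7-tetramethyl-3-[(2-methyl-1,3-dioxolan-2-yl)ethynyl]-2,3,4,5,6,7-hexahydro-1H-inden-1-one (8α-CH3, 9β-CH3, 9α-alkynyl) | CC1(C#C[C@@]2(C)C3=C(C(C)(C)CCC3)C(=O)[C@H]2C)OCCO1 | intermediate
13 | (2S,3R)-2,3,7,7-tetramethyl-3-[2-(2-methyl-1,3-dioxolan-2-yl)ethyl]-2,3,4,5,6,7-hexahydro-1H-inden-1-one | CC1(CC[C@@]2(C)C3=C(C(C)(C)CCC3)C(=O)[C@H]2C)OCCO1 | intermediate
14 | 2,3,7,7-tetramethyl-1-methylidene-3-[2-(2-methyl-1,3-dioxolan-2-yl)ethyl]-2,3,4,5,6,7-hexahydro-1H-indene (8α-CH3, 9β-CH3) | CC1(CC[C@@]2(C)C3=C(C(C)(C)CCC3)C(=C)[C@H]2C)OCCO1 | intermediate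
15 | 1-(hydroxymethyl)-2,3,7,7-tetramethyl-3-[2-(2-methyl-1,3-dioxolan-2-yl)ethyl]-2,3,4,5,6,7-hexahydro-1H-inden-1-ol (6β-OH, 6α-CH2OH) | CC1(CC[C@@]2(C)C3=C(C(C)(C)CCC3)[C@@](O)(CO)[C@H]2C)OCCO1 | intermediate
16 | 1-hydroxy-2,3,7,7-tetramethyl-3-[2-(2-methyl-1,3-dioxolan-2-yl)ethyl]-2,3,4,5,6,7-hexahydro-1H-indene-1-carbaldehyde (6β-OH, 6α-CHO) | CC1(CC[C@@]2(C)C3=C(C(C)(C)CCC3)[C@@](O)(C=O)[C@H]2C)OCCO1 | intermediate
17 | 13,13-(ethylenedioxy)-7β-hydroxy-14,15-dinorhalim-5(10)-en-6-one | CC1(CC[C@@]2(C)C3=C(C(=O)[C@H](O)[C@H]2C)C(C)(C)CCC3)OCCO1 | intermediate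
18 | 7β-(tert-butyldimethylsilyloxy)-13,13-(ethylenedioxy)-14,15-dinorhalim-5(10)-en-6-one | CC1(CC[C@@]2(C)C3=C(C(=O)[C@H](O[Si](C)(C)C(C)(C)C)[C@H]2C)C(C)(C)CCC3)OCCO1 | intermediate
19 | 7β-(tert-butyldimethylsilyloxy)-13,13-(ethylenedioxy)-14,15-dinorhalim-5(10)-en-6β-ol | CC1(CC[C@@]2(C)C3=C([C@H](O)[C@H](O[Si](C)(C)C(C)(C)C)[C@H]2C)C(C)(C)CCC3)OCCO1 | intermediate
20 | 6β,7β-bis(tert-butyldimethylsilyloxy)-13,13-(ethylenedioxy)-14,15-dinorhalim-5(10)-ene | CC1(CC[C@@]2(C)C3=C([C@H](O[Si](C)(C)C(C)(C)C)[C@H](O[Si](C)(C)C(C)(C)C)[C@H]2C)C(C)(C)CCC3)OCCO1 | intermediate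
21 | 6β,7β-bis(tert-butyldimethylsilyloxy)-14,15-dinorhalim-5(10)-en-13-one | CC(=O)CC[C@@]1(C)C2=C([C@H](O[Si](C)(C)C(C)(C)C)[C@H](O[Si](C)(C)C(C)(C)C)[C@H]1C)C(C)(C)CCC2 | intermediate
22 | triethyl phosphonoacetate | CCOC(=O)CP(=O)(OCC)OCC | starting material
23 | ethyl (13E)-6β,7β-bis(tert-butyldimethylsilyloxy)halima-5(10),13-dien-15-oate | CCOC(=O)/C=C(\C)CC[C@@]1(C)C2=C([C@H](O[Si](C)(C)C(C)(C)C)[C@H](O[Si](C)(C)C(C)(C)C)[C@H]1C)C(C)(C)CCC2 | intermediate
24 | (13E)-6β,7β-bis(tert-butyldimethylsilyloxy)halima-5(10),13-dien-15-ol | OC/C=C(\C)CC[C@@]1(C)C2=C([C@H](O[Si](C)(C)C(C)(C)C)[C@H](O[Si](C)(C)C(C)(C)C)[C@H]1C)C(C)(C)CCC2 | intermediate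
25 | (13S,14S)-6β,7β-bis(tert-butyldimethylsilyloxy)-13,14-epoxyhalim-5(10)-en-15-ol | OC[C@@H]1O[C@@]1(C)CC[C@@]2(C)C3=C([C@H](O[Si](C)(C)C(C)(C)C)[C@H](O[Si](C)(C)C(C)(C)C)[C@H]2C)C(C)(C)CCC3 | intermediate
26 | (13S,14R)-6β,7β-bis(tert-butyldimethylsilyloxy)-13,14-epoxy-15-iodohalim-5(10)-ene | IC[C@@H]1O[C@@]1(C)CC[C@@]2(C)C3=C([C@H](O[Si](C)(C)C(C)(C)C)[C@H](O[Si](C)(C)C(C)(C)C)[C@H]2C)C(C)(C)CCC3 | intermediate (not isolated)
27 | (13S)-6β,7β-bis(tert-butyldimethylsilyloxy)halima-5(10),14-dien-13-ol | C=C[C@@](C)(O)CC[C@@]1(C)C2=C([C@H](O[Si](C)(C)C(C)(C)C)[C@H](O[Si](C)(C)C(C)(C)C)[C@H]1C)C(C)(C)CCC2 | intermediate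
28 | (13S)-halima-5(10),14-diene-6β,7β,13-triol | C=C[C@@](C)(O)CC[C@@]1(C)C2=C([C@H](O)[C@H](O)[C@H]1C)C(C)(C)CCC2 | intermediate
29 | (6S,7R,8S,9R,13S)-6,13-dihydroxyhalima-5(10),14-dien-7-yl acetate | C=C[C@@](C)(O)CC[C@@]1(C)C2=C([C@H](O)[C@H](OC(C)=O)[C@H]1C)C(C)(C)CCC2 | target

**Step count and risks**

Total step count: 22. Longest linear sequence: 20 steps (steps 1, 3, 4 and 6–22 from ethyl 2-methylacetoacetate; the same length from but-3-yn-2-one through step 2).

Steps most likely to fail:

Step 7 (Nazarov cyclisation). The chiral counter-anion may not control the sense of conrotation well enough at the fully substituted C9 terminus, or the strong acid may open the propargylic dioxolane, so that enantiopurity is eroded. The fallback replaces asymmetric catalysis by resolution and sets out from 10. Cyclisation with an achiral strong acid (Tf2NH cat., CH2Cl2) followed by the same DBU equilibration should give the racemic alkynyl hydrindenone F1. Corey–Bakshi–Shibata reduction (Me-CBS oxazaborolidine, BH3·SMe2) sets the C6 carbinol under catalyst control and so turns the two enantiomers into diastereomeric allylic alcohols. The 6α-carbinol of the wanted enantiomeric series F2 (OH cis to the C8 methyl, the matched outcome for the appropriate catalyst antipode) is separated by chromatography and reoxidised with Dess–Martin periodinane, which brings the route back at 12.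

Step 12 (α-ketol ring expansion). The alkenyl carbon C5 may migrate instead of C8 without later equilibration through the enediolate, or the tertiary allylic alcohol may ionise under the Lewis acid. The fallback homologates the ketone instead of rearranging the hydroxy aldehyde and sets out from 13. Trimethylaluminium-promoted ring expansion with (trimethylsilyl)diazomethane should insert the new carbon on the saturated C6–C8 side, the alkenyl carbon being the poorer migrating group, to give the 7-silyl cyclohexenone F3. Protodesilylation (K2CO3, MeOH) gives the 7-unsubstituted halim-5(10)-en-6-one ketal F4. Its kinetic lithium enolate (LiHMDS, −78 °C; C7 is the only enolisable α-position) is hydroxylated with 2-(phenylsulfonyl)-3-phenyloxaziridine, and the epimerisable C7 carbinol should settle equatorial (7β, trans to the C8 methyl), which brings the route back at 17.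

Step 14 (C6 reduction). Facial selectivity may be poor (axial hydride delivery from the β face, leading to the 6α alcohol trans to C7–O), or the bulky hydride may not reach the doubly flanked carbonyl. The fallback uses inversion instead of direct delivery and sets out from 18. A small hydride (NaBH4, CeCl3, MeOH, −40 °C) should reduce the ketone by axial attack to the 6α-alcohol F5. Mitsunobu inversion (4-nitrobenzoic acid, PPh3, DIAD) gives the 6β-(4-nitrobenzoate) F6, and methanolysis (K2CO3, MeOH) brings the route back at 19.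

Further compounds
F1 | step 7 | racemic 12 (both enantiomers; relative configuration as drawn) | CC1(C#C[C@@]2(C)C3=C(C(C)(C)CCC3)C(=O)[C@H]2C)OCCO1
F2 | step 7 | 2,3,7,7-tetramethyl-3-[(2-methyl-1,3-dioxolan-2-yl)ethynyl]-2,3,4,5,6,7-hexahydro-1H-inden-1-ol, 6α-OH (cis to 8α-CH3), wanted enantiomeric series | CC1(C#C[C@@]2(C)C3=C(C(C)(C)CCC3)[C@@H](O)[C@H]2C)OCCO1
F3 | step 12 | 13,13-(ethylenedioxy)-7-(trimethylsilyl)-14,15-dinorhalim-5(10)-en-6-one (C7 epimers) | CC1(CC[C@@]2(C)C3=C(C(=O)C([Si](C)(C)C)[C@H]2C)C(C)(C)CCC3)OCCO1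
F4 | step 12 | 13,13-(ethylenedioxy)-14,15-dinorhalim-5(10)-en-6-one | CC1(CC[C@@]2(C)C3=C(C(=O)C[C@H]2C)C(C)(C)CCC3)OCCO1
F5 | step 14 | 7β-(tert-butyldimethylsilyloxy)-13,13-(ethylenedioxy)-14,15-dinorhalim-5(10)-en-6α-ol | CC1(CC[C@@]2(C)C3=C([C@@H](O)[C@H](O[Si](C)(C)C(C)(C)C)[C@H]2C)C(C)(C)CCC3)OCCO1
F6 | step 14 | 7β-(tert-butyldimethylsilyloxy)-13,13-(ethylenedioxy)-14,15-dinorhalim-5(10)-en-6β-yl 4-nitrobenzoate | CC1(CC[C@@]2(C)C3=C([C@H](OC(=O)c4ccc(cc4)[N+](=O)[O-])[C@H](O[Si](C)(C)C(C)(C)C)[C@H]2C)C(C)(C)CCC3)OCCO1
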